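A small charge of single-handed free catalyst, 1.6 mM against 0.50 M of each mirror substrate, turns left-handed substrate and coupling partner into left-handed product, and right-handed substrate and coupling partner into right-handed product.

| flask | left-handed substrate | right-handed substrate | coupling partner | protic impurity | free catalyst | remark | time |
|---|---|---|---|---|---|---|---|
| green | 0.50 M | 0.50 M | 0.47 M | 0.25 M | 1.6 mM | run made earlier |  |
| red | 0.50 M | 0.50 M | 0.91 M | 0.25 M | 1.6 mM | run made earlier |  |
| spring | 0.50 M | 0.50 M | 0.550 M | 0.250 M | 1.6 mM |  | 1.5 h |
| noon | 0.50 M | 0.50 M | 1.50 M | 0.250 M | 1.6 mM |  | 1.5 h |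

| run | time / min | left-handed product / % | right-handed product / % |
|---|---|---|---|
| green | 4.00 | 3.9 | 0.6 |
| green | 6.00 | 4.1 | 2.7 |
| green | 8.00 | 2.5 | 2.0 |
| green | 12.0 | 7.6 | 4.3 |
| green | 20.0 | 10.6 | 5.4 |
| green | 30.0 | 12.4 | 6.0 |
| green | 50.0 | 15.9 | 7.4 |
| red | 2.50 | 0.6 | 0.7 |
| red | 6.00 | 7.9 | 2.3 |
| red | 12.0 | 10.8 | 8.4 |
| red | 20.0 | 15.8 | 12.6 |
| red | 25.0 | 19.6 | 13.2 |
| red | 40.0 | 26.5 | 16.8 |
| red | 50.0 | 28.0 | 21.4 |

(standard deviation of a reading: 1 percentage point)

- free catalyst is single-handed; left-handed substrate and right-handed substrate are mirror images of each other, charged as a racemate, each of them at the stated concentration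
- what was read earlier has a scatter of 1 percentage point, one standard deviation
- an excess is the difference of the two amounts in percent of their sum
- an excess is below zero if the other one leads

- the flask that ends with the higher excess of left-handed product over right-handed product in the product, or "neither" when 2 percentage points or less lies between them (spring / noon / neither)
- excess of left-handed product over right-handed product in the product at the end, spring
- excess of left-handed product over right-handed product in the product at the end, noon

Follow one substrate molecule: at the fork it becomes product or stays, and if it keeps its hand, each hand is a closed account. The gap between the products then equals the gap between the substrates left, so conversion c, the part of both substrates together turned into product, bounds the excess.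

You need c for noon, and the red run offers two ways to the rate of conversion, taken as first order. The reading at 20.0 min, with c of 28.4 %, gives 0.0167 min⁻¹, while the reading at 50.0 min, with c of 49.4 %, gives 0.0136 min⁻¹. They part, and the late one cheats, because by then the red run has put about half of its partner into product. Rescaled from the mean partner of each stretch to the red charge, they become 0.0198 min⁻¹ and 0.0187 min⁻¹, which agree within the reading.

My reckoning gives noon a mean partner of 1.00 M, its charge less one substrate's charge, and so c of 85.1 %. That sets 17.5 % as the hand ceiling, the unconverted share over the converted share, the bound of a kinetic resolution. Spring's partner allows c of 55.0 % at most, so its ceiling of 81.8 % stands far off. I would therefore carry over the green run's excess, 34.8 % over its last three readings, and put noon below the ceiling.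

The forecast says spring, with 31 % for spring, less than my figure, and 5 % for noon, on the ground that “Depletion of the faster substrate then erodes the excess”.

Spring ends at 21.4 % and noon at 12.0 %, so spring leads. With the unconverted and converted shares of noon's end in place of my estimate, noon's hand ceiling falls from 17.5 % to 11.6 %, and noon's excess stands above it.

    coupling partner + protic impurity → quenched reagent (k = 1.90 × 10⁻⁴ L mol⁻¹ s⁻¹)
    coupling partner + catalyst intermediate A → free catalyst + left-handed product (k = 0.440 L mol⁻¹ s⁻¹)
    free catalyst → spent catalyst (k = 1.50 × 10⁻⁴ s⁻¹)
    coupling partner + catalyst intermediate B → free catalyst + right-handed product (k = 0.170 L mol⁻¹ s⁻¹)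
    free catalyst + left-handed substrate ⇌ catalyst intermediate A (K = 2.90 L mol⁻¹, k = 8.40 L mol⁻¹ s⁻¹)
    free catalyst + right-handed substrate ⇌ catalyst intermediate B (K = 4.40 L mol⁻¹, k = 16.0 L mol⁻¹ s⁻¹)
    left-handed substrate ⇌ right-handed substrate (k = 2.10 × 10⁻⁴ s⁻¹)

The substrates interconvert, their difference halving every 27.5 min, shorter than the run of 90 min. In noon at the end the product gap is 11 percentage points against a substrate gap of 2 points, and after 15.0 h noon shows 11.6 % over a ceiling of 0.932 %. The neighbour charged with 1.4 M of coupling partner ends at 13.0 %, its product gap 11 points against a substrate gap of 2.3 points.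

The runs are simulated for substances that don't exist.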